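The rate constants are assumed; the rest is arithmetic.

The pitfall is to take two flasks with the same loading of initiator and the same time for one flask at two strengths, when each step here is second order and the flask's time runs with the free monomer it has met.

    free monomer + initiator → living end + monomer in chains (k1 = 0.57 /M/s)
    free monomer + living end → monomer in chains + living end, rate k2*[living end]*[free monomer] (k2 = 1.5 /M/s)
    living end + free monomer → dead end (k3 = 0.25 /M/s)

| setting | south | north-west |
|---|---|---|
| free monomer | 0.40 M | 0.20 M |
| initiator | 5 mol% | 5 mol% |
| time | 8.0 s | 8.0 s |
- the average divides the monomer in chains by the number of chains begun, living and dead together
- run time (south): 8.0 s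
- which of the two ends with the longer chains by the average number of monomer units in a chain (chains begun, living or dead) ("neither" if they lie within 10%) (south / north-west / neither)
- average number of monomer units in a chain (chains begun, living or dead) at the end, south
- average number of monomer units in a chain (chains begun, living or dead) at the end, north-west

Let M be the free monomer concentration. In south, with M held at its charge, 0.57 /M/s times charge times time gives 1.82: this is the initiator clock θ, the time integral of the step-1 constant times M. Each rate carries M, so on θ each step is pseudo-first-order: initiator falls as e^(−θ), and living ends die at r = 0.439 per unit of θ.

Solving this for D, the monomer in chains per chain begun, with g = 4.69, gives D = 1 + g[(1 − e^(−rθ))/(r(1 − e^(−θ))) − 1]. The curve of D leaves 1 with slope 1.32 per unit of θ, bends to 2.32 at θ = 1, and runs towards the level 7.00, which is 1 plus the step-2 constant over the step-3 constant.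

My first round for south gives 3.33, with 15.6% of the free monomer used. Putting the mean of M's start and end levels back in turns the clock to 1.68, and D for south to 3.16. In north-west the clock reads 0.912; I stop at one round there, with D = 2.20. My pick is south.

The forecast says south, with 3.2 for south and 2.2 for north-west, holding that “halving the concentrations simply halves the clock”.

The simulation gives south, with 3.18 for south and 2.16 for north-west. The gap comes from the difference in concentration of free monomer: with that difference taken away, north-west gives 3.18 in place of 2.16. North-west at 8.00 s keeps 41.4% of its initiator, as south does at 4.00 s with 41.4%, so at those times the two flasks stand at one point of the clock θ. For south left until 30 s, the first-round clock 6.84 gives D = 6.48 and 36.9% used, so the clock turns to 5.58 and D to 6.11; that flask gives 6.03.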